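The route rests on cutting the C5′–C6′ bond inside the saturated 1,4-diketone (C3′ ketone, C4′H(iPr), C5′H2, C6′ ketone) of the fourteen-membered triketone ring. The cyclohexene is first made by a Diels–Alder union of the oxa-bridged cembranoid diene (ring A) with an acyclic enone ester. A palladium-catalysed acylative opening of a siloxycyclopropane by a tethered acid chloride then forms C5′–C6′, unveils the C3′ ketone and closes the last ring in one operation; ring strain drives the bond and C4′ is carried through untouched. The precursor is a seco-acid in which C3′, C4′ and C5′ are a silyl cyclopropyl ether.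

Key step: step 36

Locants: ring A is numbered as a cembrane (C1–C20; C1 and C2 are shared with the cyclohexene, C15–C17 are the isopropenyl-derived carbons, C19 the exocyclic methylene); the triketone ring is numbered C1′ (quaternary ester carbon), C2′H2, C3′ ketone, C4′H(iPr), C5′H2, C6′ ketone, C7′H(Me), C8′–C10′, C11′H(Me), C12′H2, C13′ ketone, C14′H.

Assumption: the acyclic enone ester 46 is taken to show the regio-, endo- and facial preferences of the macrocyclic dienophiles in biscembranoid-type cycloadditions (C17–C14′ and C2–C1′ bonding, ester endo, attack anti to the C14 oxygen), and compounds 1, 6, 25 and 36 are taken as commercial.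

**Ring A, C10–C14 bromide**

Step 1
Reactants: 1 but-3-yn-1-ol
Product: 2 tert-butyl(but-3-yn-1-yloxy)diphenylsilane
Conditions: TBDPSCl, imidazole, CH2Cl2, 0 to 25 °C
Reagents that add atoms: tert-butyl(chloro)diphenylsilane (CC(C)(C)[Si](Cl)(c1ccccc1)c1ccccc1)
Why: Silyl ether formation on the primary alcohol gives a group that survives organoaluminium and organolithium reagents and is removed late by fluoride.

Step 2
Reactants: 2 tert-butyl(but-3-yn-1-yloxy)diphenylsilane
Product: 4 (2E)-5-[(tert-butyldiphenylsilyl)oxy]-3-methylpent-2-en-1-ol, via alkenylalane 3 (not isolated)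
Conditions: Me3Al, Cp2ZrCl2 (cat.), CH2Cl2, 0 to 25 °C; then n-BuLi, (CH2O)n, THF, −78 to 25 °C; aq. HCl
Reagents that add atoms: trimethylaluminium (C[Al](C)C); formaldehyde as paraformaldehyde (C=O)
Why: Negishi zirconium-catalysed carboalumination adds methyl and aluminium syn across the terminal alkyne with the metal on the terminal carbon, and the alanate traps formaldehyde with retention, which fixes the E geometry of the future C11=C12 alkene.

Step 3
Reactants: 4 (2E)-5-[(tert-butyldiphenylsilyl)oxy]-3-methylpent-2-en-1-ol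
Product: 5 {[(3E)-5-bromo-3-methylpent-3-en-1-yl]oxy}(tert-butyl)diphenylsilane
Conditions: CBr4, PPh3, CH2Cl2, 0 °C
Reagents that add atoms: tetrabromomethane (BrC(Br)(Br)Br)
Why: Appel bromination displaces the oxyphosphonium of the primary allylic alcohol by SN2 without allylic transposition.

**Ring A, main line**

Step 4
Reactants: 6 geraniol
Product: 7 geranyl tert-butyldimethylsilyl ether
Conditions: TBSCl, imidazole, CH2Cl2, 25 °C
Reagents that add atoms: tert-butyl(chloro)dimethylsilane (CC(C)(C)[Si](C)(C)Cl)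
Why: Silyl ether formation masks the allylic alcohol (future C2) and deactivates the adjacent alkene towards electrophilic oxidants.

Step 5
Reactants: 7 geranyl tert-butyldimethylsilyl ether
Product: 8 (S)-6,7-epoxygeranyl tert-butyldimethylsilyl ether
Conditions: ent-Shi ketone (L-fructose-derived, 30 mol%), KHSO5 (Oxone), K2CO3, Bu4NHSO4, MeCN/dimethoxymethane/aq. buffer pH 10.5, 0 °C
Reagents that add atoms: potassium peroxymonosulfate ([K+].[O-]S(=O)(=O)OO)
Why: Shi asymmetric epoxidation through a spiro dioxirane transition state selects the more electron-rich distal trisubstituted alkene, and the L-fructose-derived catalyst antipode sets the future C7 as S.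

Step 6
Reactants: 8 (S)-6,7-epoxygeranyl tert-butyldimethylsilyl ether
Product: 9 (3S,6E)-8-[(tert-butyldimethylsilyl)oxy]-2,6-dimethylocta-1,6-dien-3-ol
Conditions: Et2Al(2,2,6,6-tetramethylpiperidide), benzene, 0 °C; aq. HCl
Reagents that add atoms: none
Why: Base-induced epoxide-to-allylic-alcohol rearrangement (syn β-elimination by the aluminium amide) removes a methyl proton and opens the tertiary C–O bond, so the C7–O bond and its S configuration are untouched.

Step 7
Reactants: 9 (3S,6E)-8-[(tert-butyldimethylsilyl)oxy]-2,6-dimethylocta-1,6-dien-3-ol; 5 {[(3E)-5-bromo-3-methylpent-3-en-1-yl]oxy}(tert-butyl)diphenylsilane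
Product: 11 (2E,6S,10E)-1-[(tert-butyldimethylsilyl)oxy]-13-[(tert-butyldiphenylsilyl)oxy]-3,11-dimethyl-7-methylidenetrideca-2,10-dien-6-ol, via dilithio dianion 10 (not isolated)
Conditions: n-BuLi (2.2 equiv), TMEDA, Et2O/hexane, 0 to 25 °C; then 5, −78 to 0 °C; aq. NH4Cl
Reagents that add atoms: none
Why: Alkoxide-directed allylic lithiation of the methallylic methyl group gives a dianion whose carbon terminus is alkylated by the primary allylic bromide in an SN2 reaction, which forms C9–C10 and leaves C7 unchanged.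

Step 8
Reactants: 11 (2E,6S,10E)-1-[(tert-butyldimethylsilyl)oxy]-13-[(tert-butyldiphenylsilyl)oxy]-3,11-dimethyl-7-methylidenetrideca-2,10-dien-6-ol
Product: 12 (2E,6S,10S,11S)-10,11-epoxide of 11
Conditions: ent-Shi ketone (30 mol%), KHSO5 (Oxone), K2CO3, Bu4NHSO4, MeCN/dimethoxymethane/aq. buffer pH 10.5, 0 °C
Reagents that add atoms: potassium peroxymonosulfate ([K+].[O-]S(=O)(=O)OO)
Why: Shi asymmetric epoxidation selects the only unactivated trisubstituted alkene (C11=C12) over the 1,1-disubstituted and the allylic-ether alkenes and, with the same catalyst antipode, sets C11 and C12 as S,S.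

Step 9
Reactants: 12 (2E,6S,10S,11S)-10,11-epoxide of 11
Product: 13 (2S)-4-[(tert-butyldiphenylsilyl)oxy]-2-[(2R,6S)-6-{(3E)-5-[(tert-butyldimethylsilyl)oxy]-3-methylpent-3-en-1-yl}-5-methylideneoxan-2-yl]butan-2-ol
Conditions: camphorsulfonic acid (10 mol%), CH2Cl2, 0 °C
Reagents that add atoms: none
Why: Acid-catalysed 6-exo epoxide-opening etherification by the C7 hydroxyl at the secondary C11 with inversion closes the 2,6-trans oxane (C11 becomes R) and leaves the C12 tertiary alcohol with its S configuration retained.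

Step 10
Reactants: 13 oxane with C2 TBS ether and C14 TBDPS ether
Product: 14 (2E)-5-[(2S,6R)-6-{(2S)-4-[(tert-butyldiphenylsilyl)oxy]-2-hydroxybutan-2-yl}-3-methylideneoxan-2-yl]-3-methylpent-2-en-1-ol
Conditions: PPTS, MeOH, 25 °C
Reagents that add atoms: none
Why: Mild acidic methanolysis (selective desilylation) cleaves the primary allylic TBS ether much faster than the primary TBDPS ether.

Step 11
Reactants: 14 allylic alcohol
Product: 15 (2E)-5-[(2S,6R)-6-{(2S)-4-[(tert-butyldiphenylsilyl)oxy]-2-hydroxybutan-2-yl}-3-methylideneoxan-2-yl]-3-methylpent-2-enal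
Conditions: MnO2, CH2Cl2, 25 °C
Reagents that add atoms: none
Why: MnO2 oxidation is selective for the allylic primary alcohol and leaves the tertiary alcohol and the E alkene untouched.

Step 12
Reactants: 15 enal
Product: 16 (2S)-4-[(tert-butyldiphenylsilyl)oxy]-2-{(2R,6S)-6-[(3E)-6,6-dibromo-3-methylhexa-3,5-dien-1-yl]-5-methylideneoxan-2-yl}butan-2-ol
Conditions: CBr4, PPh3 (2 equiv), CH2Cl2, 0 °C
Reagents that add atoms: tetrabromomethane (BrC(Br)(Br)Br)
Why: Ramirez (Corey–Fuchs) dibromoolefination by the dibromomethylene ylide made in the flask converts the aldehyde into the 1,1-dibromodiene whose new carbon becomes C1.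

Step 13
Reactants: 16 1,1-dibromodiene
Product: 17 (2S)-4-[(tert-butyldiphenylsilyl)oxy]-2-{(2R,6S)-6-[(3E,5Z)-6-bromo-3,7-dimethylocta-3,5,7-trien-1-yl]-5-methylideneoxan-2-yl}butan-2-ol
Conditions: isopropenyl-B(pin), Pd2(dba)3 (cat.), tri(2-furyl)phosphine, Cs2CO3, THF/H2O, 40 °C
Reagents that add atoms: 4,4,5,5-tetramethyl-2-(prop-1-en-2-yl)-1,3,2-dioxaborolane (CC(=C)B1OC(C)(C)C(C)(C)O1)
Why: Suzuki–Miyaura mono-coupling of a 1,1-dibromoalkene occurs by oxidative addition at the less hindered bromine trans to C3, so the isopropenyl group ends trans to C3 and the remaining bromine cis to it.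

Step 14
Reactants: 17 bromotriene TBDPS ether
Product: 18 (3S)-3-{(2R,6S)-6-[(3E,5Z)-6-bromo-3,7-dimethylocta-3,5,7-trien-1-yl]-5-methylideneoxan-2-yl}butane-1,3-diol
Conditions: TBAF, THF, 0 to 25 °C; aq. NH4Cl
Reagents that add atoms: none
Why: Fluoride-mediated desilylation frees the C14 primary alcohol without affecting the vinyl bromide or the triene.

Step 15
Reactants: 18 bromotriene diol
Product: 19 (3S)-3-{(2R,6S)-6-[(3E,5Z)-6-bromo-3,7-dimethylocta-3,5,7-trien-1-yl]-5-methylideneoxan-2-yl}-3-hydroxybutanal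
Conditions: Dess–Martin periodinane, NaHCO3, CH2Cl2, 0 °C
Reagents that add atoms: none
Why: Buffered Dess–Martin oxidation converts only the primary alcohol into the β-hydroxy aldehyde and avoids elimination of the tertiary hydroxyl.

Step 16
Reactants: 19 bromotriene aldehyde
Product: 20 (1Z,3E,7S,11R,12S,14RS)-7,11-epoxycembra-1,3,8(19),15-tetraene-12,14-diol
Conditions: CrCl2 (excess), NiCl2 (cat.), DMSO/THF, 25 °C, 2 mM
Reagents that add atoms: none
Why: Nozaki–Hiyama–Kishi macrocyclisation closes the fourteen-membered carbocycle of ring A by addition of the alkenylchromium (formed from the 2-bromodiene with retention of the C1=C2 geometry) to the aldehyde, and the C14 carbinol is expected as an epimer mixture that the next two steps converge.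

Step 17
Reactants: 20 macrocyclic diol (C14 epimers)
Product: 21 (1Z,3E,7S,11R,12S)-12-hydroxy-7,11-epoxycembra-1,3,8(19),15-tetraen-14-one
Conditions: Dess–Martin periodinane, NaHCO3, CH2Cl2, 0 °C
Reagents that add atoms: none
Why: Dess–Martin oxidation of the secondary allylic alcohol erases the uncontrolled C14 centre and gives the β-hydroxy dienone.

Step 18
Reactants: 21 β-hydroxy dienone
Product: 23 (1Z,3E,7S,11R,12S,14R)-7,11-epoxycembra-1,3,8(19),15-tetraene-12,14-diol, via O12-diethylborinate 22 (not isolated)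
Conditions: Et2BOMe, THF/MeOH, −78 °C; then NaBH4; MeOH work-up
Reagents that add atoms: none
Why: Narasaka–Prasad reduction ties the C12 hydroxyl and the ketone in a six-membered boron chelate to which external hydride adds axially, giving the 1,3-syn diol and so setting C14 as R from C12.

Step 19
Reactants: 23 syn diol
Product: 24 12,14-bis(triethylsilyl) ether of 23 (diene for the cycloaddition)
Conditions: TESOTf, 2,6-lutidine, CH2Cl2, −78 to 0 °C
Reagents that add atoms: triethylsilyl trifluoromethanesulfonate (CC[Si](CC)(CC)OS(=O)(=O)C(F)(F)F)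
Why: Silylation with the silyl triflate and a hindered base protects both the secondary allylic and the tertiary alcohol and places a bulky group on C14 that later shields one diene face.

**Siloxycyclopropane ylide (C1′–C5′)**

Step 20
Reactants: 25 methyl (R)-2-hydroxy-3-methylbutanoate
Product: 26 methyl (R)-3-methyl-2-(methylsulfonyloxy)butanoate
Conditions: MsCl, Et3N, CH2Cl2, 0 °C
Reagents that add atoms: methanesulfonyl chloride (CS(=O)(=O)Cl)
Why: Mesylation with retention turns the chiral-pool hydroxyl into the leaving group for the later cyclopropane closure.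

Step 21
Reactants: 26 methyl (R)-3-methyl-2-(methylsulfonyloxy)butanoate
Product: 27 (R)-3-methyl-2-(methylsulfonyloxy)butanoic acid
Conditions: Me3SnOH, 1,2-dichloroethane, 70 °C; aq. HCl
Reagents that add atoms: trimethyltin hydroxide (C[Sn](C)(C)O)
Why: Neutral ester hydrolysis with the tin hydroxide avoids displacement or epimerisation at the sulfonate-bearing carbon.

Step 22
Reactants: 27 (R)-3-methyl-2-(methylsulfonyloxy)butanoic acid
Product: 29 methyl (R)-6-methyl-5-(methylsulfonyloxy)-4-oxoheptanoate, via acid chloride 28 (not isolated)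
Conditions: (COCl)2, DMF (cat.), CH2Cl2, 0 °C; then IZnCH2CH2CO2Me (from ICH2CH2CO2Me and Zn), Pd(PPh3)4 (cat.), THF, 25 °C
Reagents that add atoms: (3-methoxy-3-oxopropyl)zinc iodide (COC(=O)CC[Zn]I)
Why: Negishi-type palladium-catalysed acylation of the zinc homoenolate of methyl propanoate by the acid chloride forms the C2′–C3′ bond under conditions that tolerate the ester and the sulfonate.

Step 23
Reactants: 29 methyl (R)-6-methyl-5-(methylsulfonyloxy)-4-oxoheptanoate
Product: 31 methyl 3-[(2S)-2-isopropyl-1-(trimethylsilyloxy)cyclopropyl]propanoate (propanoate chain cis to isopropyl), via iodozinc cyclopropoxide 30 (not isolated)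
Conditions: CH2(ZnI)2 (from CH2I2 and Zn, PbCl2 cat.), THF, 0 to 25 °C; then Me3SiCl, 0 °C
Reagents that add atoms: bis(iodozincio)methane (I[Zn]C[Zn]I); chlorotrimethylsilane (C[Si](C)(C)Cl)
Why: Nucleophilic [2+1] cyclopropanation with the gem-dizinc reagent proceeds by chelation-controlled addition of one C–Zn bond to the ketone and intramolecular SN2 displacement of the mesylate by the other with inversion, which sets C4′ as S before the zinc alkoxide is silylated.

Step 24
Reactants: 31 siloxycyclopropane ester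
Product: 33 methyl 2-bromo-3-[(2S)-2-isopropyl-1-(trimethylsilyloxy)cyclopropyl]propanoate (C1′ epimers), via lithium enolate 32 (not isolated)
Conditions: LiN(iPr)2, THF, −78 °C; then CBr4; aq. NH4Cl
Reagents that add atoms: tetrabromomethane (BrC(Br)(Br)Br)
Why: Ester enolate formation and electrophilic α-bromination functionalise C1′, whose new centre is irrelevant because it becomes sp2 in the ylide.

Step 25
Reactants: 33 α-bromo ester
Product: 35 methyl 3-[(2S)-2-isopropyl-1-(trimethylsilyloxy)cyclopropyl]-2-(triphenyl-λ5-phosphanylidene)propanoate, via phosphonium bromide 34 (not isolated)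
Conditions: PPh3, toluene, 80 °C; then aq. K2CO3, CH2Cl2
Reagents that add atoms: triphenylphosphine (c1ccc(cc1)P(c1ccccc1)c1ccccc1)
Why: SN2 quaternisation of the phosphine by the α-bromo ester and deprotonation by carbonate give the isolable ester-stabilised phosphonium ylide.

**C6′–C14′ chain**

Step 26
Reactants: 36 (S)-citronellic acid
Product: 37 (S)-N-methoxy-N,3,7-trimethyloct-6-enamide
Conditions: MeNHOMe·HCl, EDC·HCl, Et3N, DMAP (cat.), CH2Cl2, 25 °C
Reagents that add atoms: N,O-dimethylhydroxylamine hydrochloride (CNOC.Cl)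
Why: Carbodiimide amide coupling gives the Weinreb amide that later allows clean mono-addition of a vinyl nucleophile at C13′, the C11′ stereocentre coming from the chiral pool.

Step 27
Reactants: 37 (S)-N-methoxy-N,3,7-trimethyloct-6-enamide
Product: 39 (S)-N-methoxy-N,3-dimethyl-6-oxohexanamide, via ozonide 38 (not isolated)
Conditions: O3, CH2Cl2, −78 °C; then Me2S
Reagents that add atoms: ozone ([O-][O+]=O)
Why: Ozonolysis with reductive work-up cleaves the trisubstituted alkene to the C8′ aldehyde without touching the remote stereocentre.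

Step 28
Reactants: 39 (S)-N-methoxy-N,3-dimethyl-6-oxohexanamide
Product: 40 (2E,6S)-8-[methoxy(methyl)amino]-2,6-dimethyl-8-oxooct-2-enoic acid
Conditions: methylmalonic acid, pyridine, piperidine (cat.), 90 °C
Reagents that add atoms: methylmalonic acid (CC(C(=O)O)C(=O)O)
Why: Doebner–Knoevenagel condensation followed by decarboxylation gives the thermodynamically favoured E α-methyl enoic acid and installs C7′ and C6′.

Step 29
Reactants: 40 E enoic acid
Product: 41 (2R,6S)-8-[methoxy(methyl)amino]-2,6-dimethyl-8-oxooctanoic acid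
Conditions: H2 (50 atm), Ru(OAc)2[(R)-H8-BINAP] (1 mol%), MeOH, 25 °C
Reagents that add atoms: none
Why: Carboxylate-directed asymmetric hydrogenation of the E 2-methyl-2-enoic acid by the ruthenium diphosphine catalyst of R configuration delivers hydrogen to one face and sets C7′ as R.

Step 30
Reactants: 41 saturated acid Weinreb amide
Product: 42 (2R,6S)-2,6-dimethyl-8-oxodec-9-enoic acid
Conditions: CH2=CHMgBr (3 equiv), THF, −20 to 0 °C; cold aq. HCl
Reagents that add atoms: vinylmagnesium bromide (C=C[Mg]Br)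
Why: Weinreb ketone synthesis gives the vinyl ketone because the carboxylate is inert and the Grignard reagent adds once to the amide through a stable chelate that collapses only on work-up.

Step 31
Reactants: 42 vinyl ketone acid
Product: 43 9H-fluoren-9-ylmethyl (2R,6S)-2,6-dimethyl-8-oxodec-9-enoate
Conditions: 9-fluorenylmethanol, EDC·HCl, DMAP (cat.), CH2Cl2, 25 °C
Reagents that add atoms: 9-fluorenylmethanol (OCC1c2ccccc2-c2ccccc21)
Why: Carbodiimide esterification protects the C6′ acid as a fluorenylmethyl ester that survives ozone, the ylide and heat and is later removed by a secondary amine.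

Step 32
Reactants: 43 vinyl ketone ester
Product: 45 9H-fluoren-9-ylmethyl (2R,6S)-2,6-dimethyl-8,9-dioxononanoate, via ozonide 44 (not isolated)
Conditions: O3, CH2Cl2, −78 °C; then Me2S
Reagents that add atoms: ozone ([O-][O+]=O)
Why: Ozonolysis of the vinyl ketone with reductive work-up gives the α-keto aldehyde whose aldehyde carbon becomes C14′.

**Union and endgame**

Step 33
Reactants: 35 ester-stabilised ylide; 45 α-keto aldehyde
Product: 46 1-(9H-fluoren-9-ylmethyl) 11-methyl (2R,6S,9E)-10-{[(2S)-2-isopropyl-1-(trimethylsilyloxy)cyclopropyl]methyl}-2,6-dimethyl-8-oxoundec-9-enedioate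
Conditions: CH2Cl2, 25 °C
Reagents that add atoms: none
Why: Wittig reaction of the α-branched stabilised ylide with the aldehyde carbonyl of the glyoxal gives the E trisubstituted alkene (methyl ester trans to the C13′ ketone) under thermodynamic control and without base.

Step 34
Reactants: 24 bis(triethylsilyl) diene; 46 enone ester
Product: 47 Diels–Alder adduct (cyclohexene C1, C2, C15, C17, C14′, C1′; C2 S, C1′ S, C14′ S; fluorenylmethyl ester, siloxycyclopropane and both triethylsilyl ethers intact)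
Conditions: toluene, BHT (cat.), 100 °C, sealed tube
Reagents that add atoms: none
Why: In this thermal Diels–Alder reaction of the s-cis C2=C1–C15=C17 diene the unhindered C17 terminus bonds to the less substituted C14′ and C2 to C1′, addition is suprafacial (C13′ acyl trans to the ester and cis to C2′), the two large cis substituents of the dienophile point exo so that the ester is endo and ends cis to C3, and the dienophile approaches the face anti to the bulky C14 triethylsilyloxy group, which together set C2, C1′ and C14′.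

Step 35
Reactants: 47 Diels–Alder adduct
Product: 48 seco-acid (free C6′ carboxylic acid)
Conditions: piperidine, CH2Cl2, 25 °C; pH 5 buffer
Reagents that add atoms: none
Why: E1cB cleavage of the fluorenylmethyl ester by the secondary amine frees the acid without touching the silyl ethers, the siloxycyclopropane or the hindered methyl ester.

Step 36
Reactants: 48 seco-acid
Product: 50 12,14-bis(triethylsilyl) ether of the target, via seco-acid chloride 49 (not isolated)
Conditions: 1-chloro-N,N,2-trimethylprop-1-enylamine, CH2Cl2, 0 °C; then slow addition to PdCl2(PPh3)2 (15 mol%), CO (1 atm), toluene, 80 °C, 1 mM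
Reagents that add atoms: none
Why: Proposed new method: the acid chloride, made under neutral conditions so that no HCl meets the silyl ethers, adds oxidatively to zerovalent palladium (formed in the flask from PdCl2(PPh3)2), and the electrophilic acylpalladium chloride cleaves the less substituted C3′–C5′ bond of the siloxycyclopropane while chloride takes the silyl group, leaving an acyl(β-ketoalkyl)palladium that reductively eliminates to form C5′–C6′, the bond being paid for by release of about 27 kcal/mol of ring strain. The closest known reaction is the intermolecular palladium-catalysed acylation of 1-alkyl-1-siloxycyclopropanes with acid chlorides to 1,4-diketones (and the related C-acylation of cyclopropanols), which is run here as a ring closure. The fourteen-membered ring is closed head-to-tail by this C(sp3)–C(acyl) reductive elimination from a fifteen-membered palladacycle under high dilution. No stereocentre is created: C4′ is a spectator carbon of the cyclopropane and is carried over with retention, and C7′ next to the acyl group is not enolised because no base is present. The step needs cleavage of the CH2–C(OSi) bond in preference to the CH(iPr)–C(OSi) bond, which the lower substitution at C5′ secures; reductive elimination faster than β-hydride elimination or decarbonylation, for which phosphine ligands and a CO atmosphere are used; and ring closure over oligomerisation, which the syringe-pump addition secures.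

Step 37
Reactants: 50 bis(triethylsilyl) ether of the target
Product: 51 CNP0105157.3 (target)
Conditions: HF·pyridine, pyridine, THF, 0 to 25 °C
Reagents that add atoms: none
Why: Buffered fluoride desilylation removes the secondary allylic and the tertiary triethylsilyl ether without epimerising the ketone α-centres or touching the methyl ester.

**Compound list**

1 | but-3-yn-1-ol | C#CCCO | starting material
2 | tert-butyl(but-3-yn-1-yloxy)diphenylsilane | C#CCCO[Si](c1ccccc1)(c1ccccc1)C(C)(C)C | intermediate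
3 | dimethyl{(1E)-4-[(tert-butyldiphenylsilyl)oxy]-2-methylbut-1-enyl}alane | C[Al](C)/C=C(\C)CCO[Si](c1ccccc1)(c1ccccc1)C(C)(C)C | intermediate
4 | (2E)-5-[(tert-butyldiphenylsilyl)oxy]-3-methylpent-2-en-1-ol | OC/C=C(\C)CCO[Si](c1ccccc1)(c1ccccc1)C(C)(C)C | intermediate
5 | {[(3E)-5-bromo-3-methylpent-3-en-1-yl]oxy}(tert-butyl)diphenylsilane | BrC/C=C(\C)CCO[Si](c1ccccc1)(c1ccccc1)C(C)(C)C | intermediate
6 | geraniol | CC(C)=CCC/C(C)=C/CO | starting material
7 | geranyl tert-butyldimethylsilyl ether | CC(C)=CCC/C(C)=C/CO[Si](C)(C)C(C)(C)C | intermediate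
8 | (S)-6,7-epoxygeranyl tert-butyldimethylsilyl ether | CC1(C)O[C@H]1CC/C(C)=C/CO[Si](C)(C)C(C)(C)C | intermediate
9 | (3S,6E)-8-[(tert-butyldimethylsilyl)oxy]-2,6-dimethylocta-1,6-dien-3-ol | C=C(C)[C@@H](O)CC/C(C)=C/CO[Si](C)(C)C(C)(C)C | intermediate
10 | dilithio dianion of 9 (O-lithio, C9-lithio) | [Li]CC(=C)[C@@H](O[Li])CC/C(C)=C/CO[Si](C)(C)C(C)(C)C | intermediate
11 | (2E,6S,10E)-1-[(tert-butyldimethylsilyl)oxy]-13-[(tert-butyldiphenylsilyl)oxy]-3,11-dimethyl-7-methylidenetrideca-2,10-dien-6-ol | C=C(CC/C=C(\C)CCO[Si](c1ccccc1)(c1ccccc1)C(C)(C)C)[C@@H](O)CC/C(C)=C/CO[Si](C)(C)C(C)(C)C | intermediate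
12 | (2E,6S,10S,11S)-10,11-epoxide of 11 | C=C(CC[C@@H]1O[C@@]1(C)CCO[Si](c1ccccc1)(c1ccccc1)C(C)(C)C)[C@@H](O)CC/C(C)=C/CO[Si](C)(C)C(C)(C)C | intermediate
13 | (2S)-4-[(tert-butyldiphenylsilyl)oxy]-2-[(2R,6S)-6-{(3E)-5-[(tert-butyldimethylsilyl)oxy]-3-methylpent-3-en-1-yl}-5-methylideneoxan-2-yl]butan-2-ol | C=C1CC[C@@H](O[C@H]1CC/C(C)=C/CO[Si](C)(C)C(C)(C)C)[C@@](C)(O)CCO[Si](c1ccccc1)(c1ccccc1)C(C)(C)C | intermediate
14 | (2E)-5-[(2S,6R)-6-{(2S)-4-[(tert-butyldiphenylsilyl)oxy]-2-hydroxybutan-2-yl}-3-methylideneoxan-2-yl]-3-methylpent-2-en-1-ol | C=C1CC[C@@H](O[C@H]1CC/C(C)=C/CO)[C@@](C)(O)CCO[Si](c1ccccc1)(c1ccccc1)C(C)(C)C | intermediate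
15 | (2E)-5-[(2S,6R)-6-{(2S)-4-[(tert-butyldiphenylsilyl)oxy]-2-hydroxybutan-2-yl}-3-methylideneoxan-2-yl]-3-methylpent-2-enal | C=C1CC[C@@H](O[C@H]1CC/C(C)=C/C=O)[C@@](C)(O)CCO[Si](c1ccccc1)(c1ccccc1)C(C)(C)C | intermediate
16 | (2S)-4-[(tert-butyldiphenylsilyl)oxy]-2-{(2R,6S)-6-[(3E)-6,6-dibromo-3-methylhexa-3,5-dien-1-yl]-5-methylideneoxan-2-yl}butan-2-ol | C=C1CC[C@@H](O[C@H]1CC/C(C)=C/C=C(Br)Br)[C@@](C)(O)CCO[Si](c1ccccc1)(c1ccccc1)C(C)(C)C | intermediate
17 | (2S)-4-[(tert-butyldiphenylsilyl)oxy]-2-{(2R,6S)-6-[(3E,5Z)-6-bromo-3,7-dimethylocta-3,5,7-trien-1-yl]-5-methylideneoxan-2-yl}butan-2-ol | C=C1CC[C@@H](O[C@H]1CC/C(C)=C/C=C(/C(C)=C)Br)[C@@](C)(O)CCO[Si](c1ccccc1)(c1ccccc1)C(C)(C)C | intermediate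
18 | (3S)-3-{(2R,6S)-6-[(3E,5Z)-6-bromo-3,7-dimethylocta-3,5,7-trien-1-yl]-5-methylideneoxan-2-yl}butane-1,3-diol | C=C1CC[C@@H](O[C@H]1CC/C(C)=C/C=C(/C(C)=C)Br)[C@@](C)(O)CCO | intermediate
19 | (3S)-3-{(2R,6S)-6-[(3E,5Z)-6-bromo-3,7-dimethylocta-3,5,7-trien-1-yl]-5-methylideneoxan-2-yl}-3-hydroxybutanal | C=C1CC[C@@H](O[C@H]1CC/C(C)=C/C=C(/C(C)=C)Br)[C@@](C)(O)CC=O | intermediate
20 | (1Z,3E,7S,11R,12S,14RS)-7,11-epoxycembra-1,3,8(19),15-tetraene-12,14-diol | C=C1CC[C@H]2O[C@H]1CC/C(C)=C/C=C(/C(C)=C)C(O)C[C@]2(C)O | intermediate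
21 | (1Z,3E,7S,11R,12S)-12-hydroxy-7,11-epoxycembra-1,3,8(19),15-tetraen-14-one | C=C1CC[C@H]2O[C@H]1CC/C(C)=C/C=C(/C(C)=C)C(=O)C[C@]2(C)O | intermediate
22 | O12-diethylborinate of 21 | C=C1CC[C@H]2O[C@H]1CC/C(C)=C/C=C(/C(C)=C)C(=O)C[C@]2(C)OB(CC)CC | intermediate
23 | (1Z,3E,7S,11R,12S,14R)-7,11-epoxycembra-1,3,8(19),15-tetraene-12,14-diol | C=C1CC[C@H]2O[C@H]1CC/C(C)=C/C=C(/C(C)=C)[C@H](O)C[C@]2(C)O | intermediate
24 | 12,14-bis(triethylsilyl) ether of 23 | C=C1CC[C@H]2O[C@H]1CC/C(C)=C/C=C(/C(C)=C)[C@H](O[Si](CC)(CC)CC)C[C@]2(C)O[Si](CC)(CC)CC | intermediate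
25 | methyl (R)-2-hydroxy-3-methylbutanoate | COC(=O)[C@H](O)C(C)C | starting material
26 | methyl (R)-3-methyl-2-(methylsulfonyloxy)butanoate | COC(=O)[C@H](OS(C)(=O)=O)C(C)C | intermediate
27 | (R)-3-methyl-2-(methylsulfonyloxy)butanoic acid | OC(=O)[C@H](OS(C)(=O)=O)C(C)C | intermediate
28 | (R)-3-methyl-2-(methylsulfonyloxy)butanoyl chloride | ClC(=O)[C@H](OS(C)(=O)=O)C(C)C | intermediate
29 | methyl (R)-6-methyl-5-(methylsulfonyloxy)-4-oxoheptanoate | COC(=O)CCC(=O)[C@H](OS(C)(=O)=O)C(C)C | intermediate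
30 | iodozinc cyclopropoxide (zinc alkoxide of the cyclopropanol of 31) | COC(=O)CC[C@@]1(O[Zn]I)C[C@H]1C(C)C | intermediate
31 | methyl 3-[(2S)-2-isopropyl-1-(trimethylsilyloxy)cyclopropyl]propanoate, propanoate chain cis to isopropyl | COC(=O)CC[C@@]1(O[Si](C)(C)C)C[C@H]1C(C)C | intermediate
32 | lithium ester enolate of 31 | COC(O[Li])=CC[C@@]1(O[Si](C)(C)C)C[C@H]1C(C)C | intermediate
33 | methyl 2-bromo-3-[(2S)-2-isopropyl-1-(trimethylsilyloxy)cyclopropyl]propanoate (C1′ epimers) | COC(=O)C(Br)C[C@@]1(O[Si](C)(C)C)C[C@H]1C(C)C | intermediate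
34 | {1-methoxy-1-oxo-3-[(2S)-2-isopropyl-1-(trimethylsilyloxy)cyclopropyl]propan-2-yl}triphenylphosphonium bromide | COC(=O)C(C[C@@]1(O[Si](C)(C)C)C[C@H]1C(C)C)[P+](c1ccccc1)(c1ccccc1)c1ccccc1.[Br-] | intermediate
35 | methyl 3-[(2S)-2-isopropyl-1-(trimethylsilyloxy)cyclopropyl]-2-(triphenyl-λ5-phosphanylidene)propanoate | COC(=O)C(C[C@@]1(O[Si](C)(C)C)C[C@H]1C(C)C)=P(c1ccccc1)(c1ccccc1)c1ccccc1 | intermediate
36 | (S)-citronellic acid | OC(=O)C[C@@H](C)CCC=C(C)C | starting material
37 | (S)-N-methoxy-N,3,7-trimethyloct-6-enamide | CON(C)C(=O)C[C@@H](C)CCC=C(C)C | intermediate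
38 | ozonide of 37 (3,3-dimethyl-1,2,4-trioxolane) | CON(C)C(=O)C[C@@H](C)CCC1OOC(C)(C)O1 | intermediate
39 | (S)-N-methoxy-N,3-dimethyl-6-oxohexanamide | CON(C)C(=O)C[C@@H](C)CCC=O | intermediate
40 | (2E,6S)-8-[methoxy(methyl)amino]-2,6-dimethyl-8-oxooct-2-enoic acid | CON(C)C(=O)C[C@@H](C)CC/C=C(\C)C(=O)O | intermediate
41 | (2R,6S)-8-[methoxy(methyl)amino]-2,6-dimethyl-8-oxooctanoic acid | CON(C)C(=O)C[C@@H](C)CCC[C@@H](C)C(=O)O | intermediate
42 | (2R,6S)-2,6-dimethyl-8-oxodec-9-enoic acid | C=CC(=O)C[C@@H](C)CCC[C@@H](C)C(=O)O | intermediate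
43 | 9H-fluoren-9-ylmethyl (2R,6S)-2,6-dimethyl-8-oxodec-9-enoate | C=CC(=O)C[C@@H](C)CCC[C@@H](C)C(=O)OCC1c2ccccc2-c2ccccc21 | intermediate
44 | ozonide of 43 (1,2,4-trioxolan-3-yl ketone) | O=C(C[C@@H](C)CCC[C@@H](C)C(=O)OCC1c2ccccc2-c2ccccc21)C1OOCO1 | intermediate
45 | 9H-fluoren-9-ylmethyl (2R,6S)-2,6-dimethyl-8,9-dioxononanoate | O=CC(=O)C[C@@H](C)CCC[C@@H](C)C(=O)OCC1c2ccccc2-c2ccccc21 | intermediate
46 | 1-(9H-fluoren-9-ylmethyl) 11-methyl (2R,6S,9E)-10-{[(2S)-2-isopropyl-1-(trimethylsilyloxy)cyclopropyl]methyl}-2,6-dimethyl-8-oxoundec-9-enedioate | COC(=O)/C(C[C@@]1(O[Si](C)(C)C)C[C@H]1C(C)C)=C/C(=O)C[C@@H](C)CCC[C@@H](C)C(=O)OCC1c2ccccc2-c2ccccc21 | intermediate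
47 | Diels–Alder adduct of 24 and 46 (fluorenylmethyl ester; C2 S, C1′ S, C14′ S) | C=C1CC[C@H]2O[C@H]1CC/C(C)=C/[C@H]1C(=C(C)C[C@H](C(=O)C[C@@H](C)CCC[C@@H](C)C(=O)OCC3c4ccccc4-c4ccccc43)[C@@]1(C[C@@]3(O[Si](C)(C)C)C[C@H]3C(C)C)C(=O)OC)[C@H](O[Si](CC)(CC)CC)C[C@]2(C)O[Si](CC)(CC)CC | intermediate
48 | seco-acid (C6′ carboxylic acid of 47) | C=C1CC[C@H]2O[C@H]1CC/C(C)=C/[C@H]1C(=C(C)C[C@H](C(=O)C[C@@H](C)CCC[C@@H](C)C(=O)O)[C@@]1(C[C@@]3(O[Si](C)(C)C)C[C@H]3C(C)C)C(=O)OC)[C@H](O[Si](CC)(CC)CC)C[C@]2(C)O[Si](CC)(CC)CC | intermediate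
49 | seco-acid chloride | C=C1CC[C@H]2O[C@H]1CC/C(C)=C/[C@H]1C(=C(C)C[C@H](C(=O)C[C@@H](C)CCC[C@@H](C)C(=O)Cl)[C@@]1(C[C@@]3(O[Si](C)(C)C)C[C@H]3C(C)C)C(=O)OC)[C@H](O[Si](CC)(CC)CC)C[C@]2(C)O[Si](CC)(CC)CC | intermediate
50 | 12,14-bis(triethylsilyl) ether of the target | C=C1CC[C@H]2O[C@H]1CC/C(C)=C/[C@H]1C(=C(C)C[C@@H]3C(=O)C[C@@H](C)CCC[C@@H](C)C(=O)C[C@@H](C(C)C)C(=O)C[C@@]31C(=O)OC)[C@H](O[Si](CC)(CC)CC)C[C@]2(C)O[Si](CC)(CC)CC | intermediate
51 | CNP0105157.3 | C=C1CC[C@H]2O[C@H]1CC/C(C)=C/[C@H]1C(=C(C)C[C@@H]3C(=O)C[C@@H](C)CCC[C@@H](C)C(=O)C[C@@H](C(C)C)C(=O)C[C@@]31C(=O)OC)[C@H](O)C[C@]2(C)O | target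

Total step count: 37. Longest linear sequence: 20 steps (steps 4–19, then 34–37).

**Steps most likely to fail**

Step 36 (labelled). What may go wrong: β-hydride elimination of the β-ketoalkylpalladium to the α-methylene ketone, decarbonylation of the acylpalladium, or intermolecular coupling in place of ring closure. The fallback sets out from 48 and comes back at 50, using a known acyl radical macrocyclisation onto an enone. The siloxycyclopropane of 48 would be opened with stoichiometric PdCl2(MeCN)2 in MeCN, where ring-opening and β-hydride elimination are the wanted path, to the α-methylene ketone enone acid F1. The acid would be converted with 1-chloro-N,N,2-trimethylprop-1-enylamine and then PhSeH/pyridine into the phenyl selenoester F2. Bu3SnH and AIBN in benzene at 80 °C under high dilution would give the acyl radical, which adds 14-endo to the CH2 terminus of the enone to form C5′–C6′ and give 50. In this variant C4′ is set by hydrogen transfer to the α-keto radical, so the C4′ epimers would have to be separated or equilibrated.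

Step 34. What may go wrong: poor facial selectivity (addition syn to the C14 oxygen) or loss of endo/regio control with the acyclic dienophile. The fallback sets out from 21 and comes back at 47. It uses C14 as a switchable control element. Evans–Saksena reduction of 21 (Me4NBH(OAc)3, MeCN/AcOH) would give the 1,3-anti diol, 14-epi diol F3, whose free hydroxyl presents the opposite diene face. Cycloaddition of F3 with 46 would then give the 14-epi adduct F4. MnO2 oxidation of the allylic alcohol would give the C14 ketone adduct F5. Narasaka–Prasad reduction directed by the C12 hydroxyl would restore the R carbinol in the diol adduct F6, and bis-silylation with TESOTf returns to 47.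

Step 23. What may go wrong: slow intramolecular SN2 closure at the isopropyl-bearing carbon, or lactonisation of the zinc alkoxide onto the ester. The fallback sets out from 29 and comes back at 31, replacing the dizinc reagent by a stannyl carbanion and a separate 1,3-elimination. Bu3SnCH2Li (from Bu3SnCH2I and n-BuLi, −78 °C) would add to the ketone under chelation control to give the γ-stannyl mesylate, stannyl carbinol F7. Warming would induce stereospecific destannylative 1,3-elimination with inversion at C4′ to the free cyclopropanol F8, which Me3SiCl/imidazole would convert into 31.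

Further compounds
F1 | step 36 | enone acid (α-methylene ketone at C3′/C4′, free C6′ acid) | C=C1CC[C@H]2O[C@H]1CC/C(C)=C/[C@H]1C(=C(C)C[C@H](C(=O)C[C@@H](C)CCC[C@@H](C)C(=O)O)[C@@]1(CC(=O)C(=C)C(C)C)C(=O)OC)[C@H](O[Si](CC)(CC)CC)C[C@]2(C)O[Si](CC)(CC)CC
F2 | step 36 | phenyl selenoester of F1 | C=C1CC[C@H]2O[C@H]1CC/C(C)=C/[C@H]1C(=C(C)C[C@H](C(=O)C[C@@H](C)CCC[C@@H](C)C(=O)[Se]c3ccccc3)[C@@]1(CC(=O)C(=C)C(C)C)C(=O)OC)[C@H](O[Si](CC)(CC)CC)C[C@]2(C)O[Si](CC)(CC)CC
F3 | step 34 | 14-epi diol, (1Z,3E,7S,11R,12S,14S)-7,11-epoxycembra-1,3,8(19),15-tetraene-12,14-diol | C=C1CC[C@H]2O[C@H]1CC/C(C)=C/C=C(/C(C)=C)[C@@H](O)C[C@]2(C)O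
F4 | step 34 | 14-epi adduct (free 12,14-diol, 14S) | C=C1CC[C@H]2O[C@H]1CC/C(C)=C/[C@H]1C(=C(C)C[C@H](C(=O)C[C@@H](C)CCC[C@@H](C)C(=O)OCC3c4ccccc4-c4ccccc43)[C@@]1(C[C@@]3(O[Si](C)(C)C)C[C@H]3C(C)C)C(=O)OC)[C@@H](O)C[C@]2(C)O
F5 | step 34 | C14 ketone adduct (12-hydroxy) | C=C1CC[C@H]2O[C@H]1CC/C(C)=C/[C@H]1C(=C(C)C[C@H](C(=O)C[C@@H](C)CCC[C@@H](C)C(=O)OCC3c4ccccc4-c4ccccc43)[C@@]1(C[C@@]3(O[Si](C)(C)C)C[C@H]3C(C)C)C(=O)OC)C(=O)C[C@]2(C)O
F6 | step 34 | diol adduct (free 12,14-diol, 14R) | C=C1CC[C@H]2O[C@H]1CC/C(C)=C/[C@H]1C(=C(C)C[C@H](C(=O)C[C@@H](C)CCC[C@@H](C)C(=O)OCC3c4ccccc4-c4ccccc43)[C@@]1(C[C@@]3(O[Si](C)(C)C)C[C@H]3C(C)C)C(=O)OC)[C@H](O)C[C@]2(C)O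
F7 | step 23 | stannyl carbinol, methyl (5R)-4-hydroxy-6-methyl-5-(methylsulfonyloxy)-4-[(tributylstannyl)methyl]heptanoate | COC(=O)CC[C@@](O)(C[Sn](CCCC)(CCCC)CCCC)[C@H](OS(C)(=O)=O)C(C)C
F8 | step 23 | cyclopropanol, methyl 3-[(2S)-1-hydroxy-2-isopropylcyclopropyl]propanoate | COC(=O)CC[C@@]1(O)C[C@H]1C(C)C
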